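**Retrosynthetic overview**

1. The route rests on the acyclic methine C8, which carries the methyl group C9 and the methylene C7 bound to the guaiacyl ring (4-hydroxy-3-methoxyphenyl), and which sits next to C8', the methine carrying C9'H2–OAc and the syringyl methylene C7'. This is the pattern left by methyl-metalation of a terminal alkene followed by arylation of the metalated carbon.
2. End game: a bis-O-benzyl silyl ether is desilylated, acetylated at O9', and both phenols are freed last by hydrogenolysis.
3. Key disconnection: C8–C9 and C7–aryl are cut together, giving an (R)-2-(arylmethyl)but-3-enyl silyl ether, AlMe3 and O-benzyl-4-bromoguaiacol (zirconium-catalysed asymmetric methylalumination, then zinc/palladium Negishi arylation in one pot).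
4. The alkene comes from a deconjugative Evans alkylation of the N-crotonoyl derivative of (R)-4-benzyloxazolidin-2-one with an O-benzylsyringyl bromide made from syringaldehyde (sets C8'), followed by LiBH4 cleavage and silylation.
5. No ring is formed at any stage; both benzene rings are bought. The stereocentres are set in the order C8' (auxiliary), then C8 (catalyst).

Key step: step 9

Remark: lignan-type labels are used (C7, C8, C9 on the guaiacyl half; C7', C8', C9' on the syringyl half). The sense of induction of the (−)-zirconocene is assumed to be the one it shows with unbranched 1-alkenes; if the branched alkene responds in the opposite sense, the (+)-complex is used in the same way.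

**Route**

Step 1
Reactants: 1 syringaldehyde
Product: 2 4-benzyloxy-3,5-dimethoxybenzaldehyde
Conditions: BnBr, K2CO3, DMF, 60 °C
Reagents that add atoms: benzyl bromide, BrCc1ccccc1
Why: Williamson ether synthesis, in which the phenoxide of 1 displaces bromide from benzyl bromide; the benzyl ether is chosen because it tolerates AlMe3 and the palladium coupling and is removed last by hydrogenolysis.

Step 2
Reactants: 2 4-benzyloxy-3,5-dimethoxybenzaldehyde
Product: 3 (4-benzyloxy-3,5-dimethoxyphenyl)methanol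
Conditions: NaBH4, MeOH/THF, 0 °C
Reagents that add atoms: none
Why: Borohydride reduction of an aryl aldehyde to the benzylic alcohol, which leaves the aryl ethers untouched.

Step 3
Reactants: 3 (4-benzyloxy-3,5-dimethoxyphenyl)methanol
Product: 4 2-benzyloxy-5-(bromomethyl)-1,3-dimethoxybenzene
Conditions: PBr3, CH2Cl2, 0 °C
Reagents that add atoms: phosphorus tribromide, BrP(Br)Br
Why: Bromination of a benzylic alcohol with PBr3 (phosphite ester formation, then SN2 displacement by bromide), which should be clean at 0 °C; the electron-rich bromide is used promptly.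

Step 4
Reactants: 5 (R)-4-benzyloxazolidin-2-one; 6 (E)-but-2-enoyl chloride
Product: 8 (4R)-4-benzyl-3-[(E)-but-2-enoyl]oxazolidin-2-one, via lithium oxazolidinide 7 (not isolated)
Conditions: n-BuLi, THF, −78 °C; then 6, −78 → 0 °C
Reagents that add atoms: none
Why: N-acylation of the lithiated oxazolidinone by the acid chloride, the standard way to attach the auxiliary, with the low temperature suppressing conjugate addition to the crotonoyl unit.

Step 5
Reactants: 8 (4R)-4-benzyl-3-[(E)-but-2-enoyl]oxazolidin-2-one; 4 2-benzyloxy-5-(bromomethyl)-1,3-dimethoxybenzene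
Product: 10 (4R)-4-benzyl-3-{(2R)-2-[(4-benzyloxy-3,5-dimethoxyphenyl)methyl]but-3-enoyl}oxazolidin-2-one, via sodium dienolate 9 (not isolated)
Conditions: NaN(SiMe3)2, THF, −78 °C; then 4, −78 → −40 °C; AcOH quench at low temperature
Reagents that add atoms: none
Why: Deconjugative Evans asymmetric alkylation, in which γ-deprotonation gives the chelated (Z)-dienolate 9 and the benzylic bromide attacks its α-carbon on the face away from the C4 benzyl group of the auxiliary; this sets C8' as R, because the vinyl group takes the place that methyl has in a propionyl enolate and so the (R)-auxiliary is the one required.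

Step 6
Reactants: 10 (4R)-4-benzyl-3-{(2R)-2-[(4-benzyloxy-3,5-dimethoxyphenyl)methyl]but-3-enoyl}oxazolidin-2-one
Product: 11 (2R)-2-[(4-benzyloxy-3,5-dimethoxyphenyl)methyl]but-3-en-1-ol
Conditions: LiBH4, MeOH (1 equiv), Et2O, 0 °C
Reagents that add atoms: none
Why: Reductive cleavage of the N-acyl oxazolidinone by hydride attack at the exocyclic carbonyl gives the primary alcohol and returns the auxiliary, and the cold, weakly basic medium should leave C8' and the position of the alkene unchanged.

Step 7
Reactants: 11 (2R)-2-[(4-benzyloxy-3,5-dimethoxyphenyl)methyl]but-3-en-1-ol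
Product: 12 tert-butyl{(2R)-2-[(4-benzyloxy-3,5-dimethoxyphenyl)methyl]but-3-enyloxy}dimethylsilane
Conditions: TBSCl, imidazole, DMF, rt
Reagents that add atoms: tert-butyldimethylsilyl chloride, CC(C)(C)[Si](C)(C)Cl
Why: Imidazole-promoted silylation of a primary alcohol; the silyl ether is inert to AlMe3 and to the coupling and is later removed by fluoride without touching the benzyl ethers.

Step 8
Reactants: 13 4-bromo-2-methoxyphenol
Product: 14 1-benzyloxy-4-bromo-2-methoxybenzene
Conditions: BnBr, K2CO3, DMF, rt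
Reagents that add atoms: benzyl bromide, BrCc1ccccc1
Why: Williamson ether synthesis on the phenol, which leaves the aryl bromide available for oxidative addition.

Step 9
Reactants: 12 tert-butyl{(2R)-2-[(4-benzyloxy-3,5-dimethoxyphenyl)methyl]but-3-enyloxy}dimethylsilane; 15 trimethylaluminium; 14 1-benzyloxy-4-bromo-2-methoxybenzene
Product: 18 tert-butyl{(2R,3S)-2-[(4-benzyloxy-3,5-dimethoxyphenyl)methyl]-4-(4-benzyloxy-3-methoxyphenyl)-3-methylbutoxy}dimethylsilane, via alkylalane 16 (not isolated), via alkylzinc triflate 17 (not isolated)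
Conditions: AlMe3 (3 equiv), methylaluminoxane (MeAlO)n, (−)-bis(1-neomenthylindenyl)zirconium dichloride [(NMI)2ZrCl2, 5–10 mol %], CH2Cl2, 0 °C → rt; volatiles removed in vacuo; Zn(OTf)2, DMF, 70 °C; then 14 (excess), Pd[P(t-Bu)3]2 (5 mol %), rt → 50 °C
Reagents that add atoms: none
Why: Proposed new method: AlMe3 and (MeAlO)n turn (NMI)2ZrCl2 into a cationic methylzirconocene that inserts the terminal alkene with zirconium on C7 and methyl on C8, exchange with aluminium releases alane 16, Zn(OTf)2 in DMF passes its alkyl group to zinc (17), and this transfers to the arylpalladium bromide formed from 14 and zerovalent palladium, reductive elimination forming the C7–aryl bond. The closest known reaction type is the zirconium-catalysed asymmetric carboalumination of unbranched 1-alkenes with one-pot zinc- and palladium-mediated Negishi coupling; what is new is an alkene with a stereogenic allylic branch. No ring is closed. The new stereocentre C8 is controlled by the catalyst: the (−)-enantiomer of the neomenthylindenyl complex is the one that gives (R)-2-methylalkyl alanes from simple 1-alkenes, and the same spatial sense gives R in 16 and, once C7 carries the aryl group and drops in priority, S at C8 in 18. The step needs methyl on the internal carbon, which the usual regiochemistry of carboalumination of monosubstituted alkenes secures, and it needs face selectivity, on which C8' with its two CH2 arms of similar size should exert little bias of its own, while C8' itself is not touched. Competing transfer of the methyl groups left on aluminium is absorbed by the excess of 14 after the free AlMe3 has been pumped off.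

Step 10
Reactants: 18 tert-butyl{(2R,3S)-2-[(4-benzyloxy-3,5-dimethoxyphenyl)methyl]-4-(4-benzyloxy-3-methoxyphenyl)-3-methylbutoxy}dimethylsilane
Product: 19 (2R,3S)-2-[(4-benzyloxy-3,5-dimethoxyphenyl)methyl]-4-(4-benzyloxy-3-methoxyphenyl)-3-methylbutan-1-ol
Conditions: Bu4NF, THF, rt
Reagents that add atoms: none
Why: Fluoride-driven cleavage of the silyl ether, which leaves the benzyl aryl ethers and both stereocentres unaffected.

Step 11
Reactants: 19 (2R,3S)-2-[(4-benzyloxy-3,5-dimethoxyphenyl)methyl]-4-(4-benzyloxy-3-methoxyphenyl)-3-methylbutan-1-ol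
Product: 20 (2R,3S)-2-[(4-benzyloxy-3,5-dimethoxyphenyl)methyl]-4-(4-benzyloxy-3-methoxyphenyl)-3-methylbutyl acetate
Conditions: Ac2O, pyridine, DMAP (cat.), CH2Cl2, rt
Reagents that add atoms: acetic anhydride, CC(=O)OC(C)=O
Why: DMAP-catalysed acetylation of the primary alcohol, the only free hydroxyl because both phenols are still benzylated, which is why acetylation precedes debenzylation.

Step 12
Reactants: 20 (2R,3S)-2-[(4-benzyloxy-3,5-dimethoxyphenyl)methyl]-4-(4-benzyloxy-3-methoxyphenyl)-3-methylbutyl acetate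
Product: 21 (2R,3S)-2-[(4-hydroxy-3,5-dimethoxyphenyl)methyl]-4-(4-hydroxy-3-methoxyphenyl)-3-methylbutyl acetate (CID53359579)
Conditions: H2 (1 atm), Pd/C, EtOAc, rt
Reagents that add atoms: none
Why: Hydrogenolysis of the two benzyl aryl ethers over Pd/C under neutral conditions, which spares the acetate, the aryl methyl ethers and the two sp3 stereocentres (neither benzylic carbon carries a heteroatom).

**Compound list**

1 | syringaldehyde (4-hydroxy-3,5-dimethoxybenzaldehyde) | COc1cc(C=O)cc(OC)c1O | starting material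
2 | 4-benzyloxy-3,5-dimethoxybenzaldehyde | COc1cc(C=O)cc(OC)c1OCc1ccccc1 | intermediate
3 | (4-benzyloxy-3,5-dimethoxyphenyl)methanol | COc1cc(CO)cc(OC)c1OCc1ccccc1 | intermediate
4 | 2-benzyloxy-5-(bromomethyl)-1,3-dimethoxybenzene | COc1cc(CBr)cc(OC)c1OCc1ccccc1 | intermediate
5 | (R)-4-benzyloxazolidin-2-one | O=C1N[C@H](Cc2ccccc2)CO1 | starting material
6 | (E)-but-2-enoyl chloride | C/C=C/C(=O)Cl | starting material
7 | N-lithio derivative of (R)-4-benzyloxazolidin-2-one | [Li]N1[C@H](Cc2ccccc2)COC1=O | intermediate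
8 | (4R)-4-benzyl-3-[(E)-but-2-enoyl]oxazolidin-2-one | C/C=C/C(=O)N1[C@H](Cc2ccccc2)COC1=O | intermediate
9 | sodium (Z)-dienolate of 8 | C=C/C=C(\O[Na])N1[C@H](Cc2ccccc2)COC1=O | intermediate
10 | (4R)-4-benzyl-3-{(2R)-2-[(4-benzyloxy-3,5-dimethoxyphenyl)methyl]but-3-enoyl}oxazolidin-2-one | C=C[C@H](C(=O)N1[C@H](Cc2ccccc2)COC1=O)Cc1cc(OC)c(OCc2ccccc2)c(OC)c1 | intermediate
11 | (2R)-2-[(4-benzyloxy-3,5-dimethoxyphenyl)methyl]but-3-en-1-ol | C=C[C@H](CO)Cc1cc(OC)c(OCc2ccccc2)c(OC)c1 | intermediate
12 | tert-butyl{(2R)-2-[(4-benzyloxy-3,5-dimethoxyphenyl)methyl]but-3-enyloxy}dimethylsilane | C=C[C@H](CO[Si](C)(C)C(C)(C)C)Cc1cc(OC)c(OCc2ccccc2)c(OC)c1 | intermediate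
13 | 4-bromo-2-methoxyphenol | COc1cc(Br)ccc1O | starting material
14 | 1-benzyloxy-4-bromo-2-methoxybenzene | COc1cc(Br)ccc1OCc1ccccc1 | intermediate
15 | trimethylaluminium | C[Al](C)C | starting material
16 | {(2R,3R)-4-(4-benzyloxy-3,5-dimethoxyphenyl)-3-[(tert-butyldimethylsilyloxy)methyl]-2-methylbutyl}dimethylaluminium | C[Al](C)C[C@H](C)[C@H](CO[Si](C)(C)C(C)(C)C)Cc1cc(OC)c(OCc2ccccc2)c(OC)c1 | intermediate
17 | {(2R,3R)-4-(4-benzyloxy-3,5-dimethoxyphenyl)-3-[(tert-butyldimethylsilyloxy)methyl]-2-methylbutyl}zinc trifluoromethanesulfonate | O=S(=O)(O[Zn]C[C@H](C)[C@H](CO[Si](C)(C)C(C)(C)C)Cc1cc(OC)c(OCc2ccccc2)c(OC)c1)C(F)(F)F | intermediate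
18 | tert-butyl{(2R,3S)-2-[(4-benzyloxy-3,5-dimethoxyphenyl)methyl]-4-(4-benzyloxy-3-methoxyphenyl)-3-methylbutoxy}dimethylsilane | COc1cc(C[C@H](C)[C@H](CO[Si](C)(C)C(C)(C)C)Cc2cc(OC)c(OCc3ccccc3)c(OC)c2)ccc1OCc1ccccc1 | intermediate
19 | (2R,3S)-2-[(4-benzyloxy-3,5-dimethoxyphenyl)methyl]-4-(4-benzyloxy-3-methoxyphenyl)-3-methylbutan-1-ol | COc1cc(C[C@H](C)[C@H](CO)Cc2cc(OC)c(OCc3ccccc3)c(OC)c2)ccc1OCc1ccccc1 | intermediate
20 | (2R,3S)-2-[(4-benzyloxy-3,5-dimethoxyphenyl)methyl]-4-(4-benzyloxy-3-methoxyphenyl)-3-methylbutyl acetate | COc1cc(C[C@H](C)[C@H](COC(C)=O)Cc2cc(OC)c(OCc3ccccc3)c(OC)c2)ccc1OCc1ccccc1 | intermediate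
21 | (2R,3S)-2-[(4-hydroxy-3,5-dimethoxyphenyl)methyl]-4-(4-hydroxy-3-methoxyphenyl)-3-methylbutyl acetate (CID53359579) | COc1cc(C[C@H](C)[C@H](COC(C)=O)Cc2cc(OC)c(O)c(OC)c2)ccc1O | target

**Step count and risks**

Total step count: 12.
Longest linear sequence: 10 steps (steps 1, 2, 3, 5, 6, 7, 9, 10, 11, 12).

Steps most likely to fail:

1. Step 9 (one-pot methylalumination and arylation). Insertion of the allylically branched alkene may be slow, so that β-hydride loss from the alkylzirconium and hydrometalation compete. The resident centre C8' may oppose the catalyst and erode face selectivity at C8. In the coupling, methyl transfer from aluminium may outrun transfer of the β-branched alkyl group. The fallback uses known chemistry, sets out from 12 and returns at 18. The alkene of 12 is cleaved (OsO4 cat., NaIO4, 2,6-lutidine, dioxane/H2O) to (2S)-3-(4-benzyloxy-3,5-dimethoxyphenyl)-2-[(tert-butyldimethylsilyloxy)methyl]propanal F1. This is homologated with dimethyl (1-diazo-2-oxopropyl)phosphonate and K2CO3 in MeOH at 0 °C (Ohira–Bestmann reaction) to tert-butyl{(2R)-2-[(4-benzyloxy-3,5-dimethoxyphenyl)methyl]but-3-ynyloxy}dimethylsilane F2. Syn-methylalumination of the alkyne with 15 and Cp2ZrCl2 in CH2Cl2 gives {(1E,3R)-4-(4-benzyloxy-3,5-dimethoxyphenyl)-3-[(tert-butyldimethylsilyloxy)methyl]-2-methylbut-1-enyl}dimethylaluminium F3, which is not isolated but coupled with 14 (Pd(PPh3)4, ZnCl2, THF) to tert-butyl{(2R,3E)-2-[(4-benzyloxy-3,5-dimethoxyphenyl)methyl]-4-(4-benzyloxy-3-methoxyphenyl)-3-methylbut-3-enyloxy}dimethylsilane F4. Catalyst-controlled hydrogenation of this trisubstituted alkene (H2, [Ir(cod)(L)]B[3,5-(CF3)2C6H3]4 with L a chiral phosphinooxazoline, CH2Cl2), using the ligand enantiomer that delivers hydrogen to give S at C8, should lead to 18 with the benzyl ethers intact.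

2. Step 5 (deconjugative alkylation). The dienolate may be alkylated at the γ-carbon or twice, and proton exchange between product and dienolate may erode the diastereoselectivity or move the alkene into conjugation. The fallback sets out from 5 and 4, carries the vinyl group in masked form, and returns at 12. γ-Butyrolactone is opened with PhSeNa (from PhSeSePh and NaBH4, DMF, 120 °C) to 4-(phenylselanyl)butanoic acid F5, which (COCl)2 with catalytic DMF converts into 4-(phenylselanyl)butanoyl chloride F6. Acylation of 5 through its lithium salt 7 gives (4R)-4-benzyl-3-[4-(phenylselanyl)butanoyl]oxazolidin-2-one F7. NaN(SiMe3)2 in THF at −78 °C forms the sodium (Z)-enolate of that imide F8, which has no γ-position to compete and is alkylated by 4 in an ordinary Evans alkylation to (4R)-4-benzyl-3-{(2R)-2-[(4-benzyloxy-3,5-dimethoxyphenyl)methyl]-4-(phenylselanyl)butanoyl}oxazolidin-2-one F9. LiBH4 reduction gives (2R)-2-[(4-benzyloxy-3,5-dimethoxyphenyl)methyl]-4-(phenylselanyl)butan-1-ol F10, and TBSCl with imidazole gives tert-butyl{(2R)-2-[(4-benzyloxy-3,5-dimethoxyphenyl)methyl]-4-(phenylselanyl)butoxy}dimethylsilane F11. H2O2 with pyridine in CH2Cl2 (0 °C → rt) oxidises selenium to the selenoxide of that silyl ether F12, whose syn-elimination at room temperature forms the terminal alkene 12.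

3. Step 6 (hydride cleavage of the auxiliary). The cleavage may be accompanied by base-promoted migration of the alkene into conjugation with loss of the C8' configuration, or by hydride attack at the ring carbonyl of the auxiliary. The fallback sets out from 10, separates removal of the auxiliary from the reduction, and returns at 11. LiOH and H2O2 in THF/H2O at 0 °C hydrolyse the imide to (2R)-2-[(4-benzyloxy-3,5-dimethoxyphenyl)methyl]but-3-enoic acid F13. Me3SiCHN2 in MeOH/toluene gives methyl (2R)-2-[(4-benzyloxy-3,5-dimethoxyphenyl)methyl]but-3-enoate F14. i-Bu2AlH in CH2Cl2 at −78 °C, a non-basic hydride, reduces the ester to alcohol 11.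

**Further compounds**

F1 | step 9 | (2S)-3-(4-benzyloxy-3,5-dimethoxyphenyl)-2-[(tert-butyldimethylsilyloxy)methyl]propanal | O=C[C@H](CO[Si](C)(C)C(C)(C)C)Cc1cc(OC)c(OCc2ccccc2)c(OC)c1
F2 | step 9 | tert-butyl{(2R)-2-[(4-benzyloxy-3,5-dimethoxyphenyl)methyl]but-3-ynyloxy}dimethylsilane | C#C[C@H](CO[Si](C)(C)C(C)(C)C)Cc1cc(OC)c(OCc2ccccc2)c(OC)c1
F3 | step 9 | {(1E,3R)-4-(4-benzyloxy-3,5-dimethoxyphenyl)-3-[(tert-butyldimethylsilyloxy)methyl]-2-methylbut-1-enyl}dimethylaluminium | C[Al](C)/C=C(\C)[C@H](CO[Si](C)(C)C(C)(C)C)Cc1cc(OC)c(OCc2ccccc2)c(OC)c1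
F4 | step 9 | tert-butyl{(2R,3E)-2-[(4-benzyloxy-3,5-dimethoxyphenyl)methyl]-4-(4-benzyloxy-3-methoxyphenyl)-3-methylbut-3-enyloxy}dimethylsilane | COc1cc(/C=C(\C)[C@H](CO[Si](C)(C)C(C)(C)C)Cc2cc(OC)c(OCc3ccccc3)c(OC)c2)ccc1OCc1ccccc1
F5 | step 5 | 4-(phenylselanyl)butanoic acid | OC(=O)CCC[Se]c1ccccc1
F6 | step 5 | 4-(phenylselanyl)butanoyl chloride | ClC(=O)CCC[Se]c1ccccc1
F7 | step 5 | (4R)-4-benzyl-3-[4-(phenylselanyl)butanoyl]oxazolidin-2-one | O=C(CCC[Se]c1ccccc1)N1[C@H](Cc2ccccc2)COC1=O
F8 | step 5 | sodium (Z)-enolate of (4R)-4-benzyl-3-[4-(phenylselanyl)butanoyl]oxazolidin-2-one | [Na]O/C(=C\CC[Se]c1ccccc1)N1[C@H](Cc2ccccc2)COC1=O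
F9 | step 5 | (4R)-4-benzyl-3-{(2R)-2-[(4-benzyloxy-3,5-dimethoxyphenyl)methyl]-4-(phenylselanyl)butanoyl}oxazolidin-2-one | c1ccccc1[Se]CC[C@H](C(=O)N1[C@H](Cc2ccccc2)COC1=O)Cc1cc(OC)c(OCc2ccccc2)c(OC)c1
F10 | step 5 | (2R)-2-[(4-benzyloxy-3,5-dimethoxyphenyl)methyl]-4-(phenylselanyl)butan-1-ol | c1ccccc1[Se]CC[C@H](CO)Cc1cc(OC)c(OCc2ccccc2)c(OC)c1
F11 | step 5 | tert-butyl{(2R)-2-[(4-benzyloxy-3,5-dimethoxyphenyl)methyl]-4-(phenylselanyl)butoxy}dimethylsilane | c1ccccc1[Se]CC[C@H](CO[Si](C)(C)C(C)(C)C)Cc1cc(OC)c(OCc2ccccc2)c(OC)c1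
F12 | step 5 | selenoxide of tert-butyl{(2R)-2-[(4-benzyloxy-3,5-dimethoxyphenyl)methyl]-4-(phenylselanyl)butoxy}dimethylsilane | [O-][Se+](CC[C@H](CO[Si](C)(C)C(C)(C)C)Cc1cc(OC)c(OCc2ccccc2)c(OC)c1)c1ccccc1
F13 | step 6 | (2R)-2-[(4-benzyloxy-3,5-dimethoxyphenyl)methyl]but-3-enoic acid | C=C[C@H](C(=O)O)Cc1cc(OC)c(OCc2ccccc2)c(OC)c1
F14 | step 6 | methyl (2R)-2-[(4-benzyloxy-3,5-dimethoxyphenyl)methyl]but-3-enoate | C=C[C@H](C(=O)OC)Cc1cc(OC)c(OCc2ccccc2)c(OC)c1
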